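## Structural features

Numbering used throughout: C1 is the acetoxy carbon; C2=C3(Me)–C4(=O)–C5 complete the five-membered ring; C6 is the exocyclic CH; C7(Me), C8, C9, C10 are the oxolane carbons; C11 is the CMe2 carbon; C12, C13, C14 (CHMe) and C15 (ketone) complete the large ring.

Target 31 is a tricycle made of a cyclopentenone (ring A, C1–C5), an oxolane (ring B, C7–C10 plus oxygen) and a twelve-membered carbocycle (ring C, C1 and C5–C15). Ring C contains the C5=C6 alkene, which is exocyclic to ring A, and is bridged by the ring B oxygen between C7 and C10. Ring A is a cross-conjugated dienone, C2=C3(Me)–C4(=O)–C5=C6, and its sp3 carbon C1 is quaternary, carrying the acetate, C2, C5 and the C15 ketone. There are four stereocentres: C1 (S); C7 (S) and C10 (S), trans across ring B; and C14 (R). C1 and C14 flank the C15 carbonyl, C7 sits directly on C6, C10 is next to the quaternary C11, and no two stereocentres are bonded to each other. The fragile points are the tertiary, doubly allylic acetate α to a ketone, the dienone (a Michael acceptor whose exocyclic geometry can be lost by addition–elimination or by light) and the enolisable C14–H. The real difficulty is the trisubstituted C5=C6 alkene: it joins ring A to the fully substituted C7 and must hold C7 on the side of the quaternary C1, away from the C4 carbonyl (5E), an arrangement that is unlikely to be the relaxed one before ring C exists. Closing ring C with control of the isolated C14 centre is the second problem. The key step uses the fact that C4 and the hydrogen on C6 are cis across C5=C6. That is the imprint of syn addition of hydrogen and an aldehyde carbon across a C5≡C6 alkyne, and because C4 and C5 are tied 1,3 through C3=C2–C1 the addition closes ring A in the 5-exo mode.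

## Logic of the disconnections

**31 to 30.** The C12–C13 bond is cut, together with the C14–H bond. It lies in the unfunctionalised half of ring C, far from the crowded C1, and cutting it leaves an enone terminus at C13/C14 and a carbon radical at C12 that a carboxyl derivative can release. Ring C and the C14 stereocentre disappear. The forward step must close a twelve-membered ring by radical addition faster than the radical is quenched, and must deliver hydrogen to one face of C14.

**30 to 29, 27, 26 and 25.** No skeletal bond is cut. The N-acyloxy ester, the C1 acetate and the carboxyl oxidation level go back to a primary and a tertiary silyl ether. The radical precursor and the acetate cannot survive the hydride and organomagnesium steps that build C15, so they must come after those steps. The forward steps must remove both silyl groups of 25 without harming two enones and oxidise the primary alcohol of 26 beside a free tertiary ketol.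

**25 to 24, 23, 22 and 21.** The C14–C15 bond is cut (isopropenyl nucleophile plus a C15 aldehyde from the ester), and the C4 and C15 carbonyls go back to carbinols. C4 must stay masked as the silyl ether while C15 is built, and one oxidation then creates both ketones. Three carbons and both enone systems are removed. The forward sequence must cleave the secondary silyl ether at C4 of 23 in the presence of the tertiary one at C1.

**21 to 20.** The C4–C5 bond is cut, with the C6–H and O–Si bonds. This is the only cut that removes ring A and the alkene geometry at once, because syn addition across C5≡C6 dictates that C7 ends trans to C4. The result is an acyclic alkynal. The forward step must couple an enal carbonyl with a very hindered alkyne, with 1,2-selectivity and without loss of the Z geometry of the enal.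

**20 to 19, 18 and 17.** Only the oxidation level at C4 and the protecting groups at C1 and C4 change. The Z-enal is the most labile function and is made last. C1 must be capped before the aldehyde exists, because a free C1 hydroxyl would close onto it as a five-membered hemiacetal. The forward steps must cleave a primary silyl ether selectively and oxidise without isomerisation or lactonisation.

**17 to 9 and 16.** The C1–C5 bond is cut. This is the convergent cut: it splits the molecule into two fragments of similar size and creates C1 by addition to an activated ketone. The forward step must deliver the alkynyl group to one face of the keto ester under catalyst control, because the stereocentres of 9 are too far away to help.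

**16 to 14 and 15, then 13, 12, 11 and 10.** The C1–C2 bond is cut (alkenyl nucleophile plus oxalate), then C2–I, and then the C3–CH3 and C2–Mg bonds. The C2=C3 geometry is fixed at the very beginning by a chelate-controlled anti carbometallation. The forward steps must retain the alkene geometry through halogen–metal exchange and acylate only once.

**9 to 8 and 7.** The C5–C6 bond is cut (one-carbon homologation of an aldehyde). The alkyne carbon C5 is added to an oxygenated C6 that the ring-forming step provides for free.

**7 to 6.** The O–C7 bond is cut, along with the C6–O bond. Ring B and the C7 stereocentre are removed, leaving an open-chain alkenol with one stereocentre. The forward step must be trans-selective on a 1,1-disubstituted alkene.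

**6 to 5, 4, then 1 and 3 (from 2).** The C10–H bond, the O–Si bond and the C9–C10 bond are cut. C10 becomes a ketone carbon that is already present as the carbonyl of 1, and C11 with its two methyl groups comes ready-made. The forward steps must stop at mono-addition to the lactone and reduce the ketone with reagent control.

## Other disconnections considered

**Alternative 1:** The cut is C14–C15 of ring C. In the forward direction the alkenyl iodide aldehyde A2 would be treated with excess CrCl2 and catalytic NiCl2 at high dilution; the alkenylchromium species adds to the C15 aldehyde and closes the twelve-membered ring as the allylic alcohol A1.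
- In its favour: this ring closure is polar and chemoselective for the aldehyde, it tolerates enones and silyl ethers, and it does not depend on the lifetime of a radical. As a macrocyclisation event it is the more dependable of the two plans.
- Against it here: the chain terminus needs two more carbons (C13 and the iodoalkene carbon C14) than the lactone supplies. After closure, C15 must be oxidised and the C14 methylene reduced to CHMe in the presence of the dienone, and the C1 silyl group must still be exchanged for acetate.
- Structure: it addresses ring C only and would still need a step such as step 14 for ring A and the alkene geometry.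
- Mechanism: C14 would be set in a separate reduction, again by the substrate, so on stereocontrol at C14 the two plans are equal. The alternative has a small advantage in that the C15 hydroxyl could direct a hydrogenation.
- Step economy: the chosen plan forms C12–C13 and C14 in one step and is shorter by about three steps.

**Alternative 2:** The cuts are O–C10 and C10–C11 of ring B. In the forward direction the diazoketone A4 would be decomposed with Cu(acac)2; the carbene carbon C10 is captured by the tertiary prenyl ether oxygen on C7, and a [2,3]-shift of the prenyl group gives the oxolanone A3.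
- In its favour: one step makes ring B, the C10 centre and the congested C10–C11 bond, and the rearranged prenyl group leaves C12=C13 as a vinyl group. No carbon has to be sacrificed later, so on atom economy at that terminus it is the better plan.
- Against it here: the 2,5-trans outcome depends on distinguishing methyl from silyloxymethyl at C7, two groups of similar size. The tertiary prenyl ether must first be made in enantioenriched form. [1,2]-Shift and C–H insertion can compete. The C9 ketone must afterwards be removed in two or three steps.
- Structure: it covers only C6–C13 and leaves ring A, the alkene and ring C untouched.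
- Mechanism: it relays C7 to C10 through a cyclic transition state, whereas the chosen plan sets C10 by catalyst-controlled reduction and C7 by an inherently trans-selective cyclisation, each independently reliable.
- Step economy: the chosen plan reaches the same sector in four steps from two commercial compounds and is clearly shorter.

**Alternative 3:** The cut is O–C7 of ring B. In the forward direction the alkenol A6 (the same substance as 6) cyclises under Co(modp)2, O2 and tBuOOH to the trans oxolanylmethanol A5 (the same substance as 7).
- In its favour: the trans selectivity is inherent, C6 is oxygenated in the same step, and the substrate is a simple chiral alcohol.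
- Against it as the centre of a strategy: it makes one C–O bond, one ring and one stereocentre and does not touch the real difficulties (C1, the C5=C6 geometry, ring C). 1,1-Disubstituted alkenes are the less favourable substrates for this reaction.
- Structure: it solves ring B only.
- Mechanism: it is a radical aerobic process with substrate-controlled diastereoselection, complementary to the metallacycle logic of step 14 and not in competition with it.
- Step economy: for ring B it is the exact equal of the chosen plan, because the chosen plan contains it as step 4. The choice is therefore about which step carries the strategy, and that is the one which builds ring A and fixes the alkene.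

Key step: step 14

**Remarks on the chemistry (before the route)**
- Abbreviations: TES = triethylsilyl; TBDPS = tert-butyldiphenylsilyl; Ox = (2S,5S)-5-[4-(TBDPS-oxy)-2-methylbutan-2-yl]-2-methyloxolan-2-yl (oxolane C2 = C7, oxolane C5 = C10; the chain-bearing substituent at C2 and the side chain at C5 are trans).
- Assumption: the antipode of the amino alcohol ligand in step 10 is taken to be the one that delivers the alkynyl group to the Si face of the C1 carbonyl of 16 (sequence O > CO2Me > alkenyl); if that ligand series directs to the other face, its mirror image is used.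
- Assumption: C4 in 21–24 and C15 in 23–24 are formed without control and both become carbonyl carbons in step 18; C4 is drawn as one epimer for definiteness and C15 is left undefined.
- Structure check: the exocyclic alkene keeps one geometry from 21 to 31 (C7 trans to C4, cis to C1). Its descriptor is 5Z while C4 is a carbinol carbon and 5E once C4 is a ketone, because the sequence-rule priority at C5 changes. C1 is S in every compound from 17 to 31.
- Precursor design: the C1 silyl ether is kept as TES. It is the smallest group that survives the organometallic steps beside an already very hindered alkyne, it belongs to a different reactivity class (tertiary) from the secondary allylic TES ether created at C4, and it leaves together with the TBDPS group in step 19.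

## Route

**Step 1**
Reactants: 1 3,3-dimethyloxolan-2-one (α,α-dimethyl-γ-butyrolactone); 2 4-bromo-2-methylbut-1-ene
Product: 4 1-hydroxy-3,3,7-trimethyloct-7-en-4-one (in equilibrium with its cyclic hemiketal), via (3-methylbut-3-en-1-yl)magnesium bromide 3 (not isolated)
Conditions: 2, Mg, THF, rt; then 1, THF, −78 to 0 °C; aqueous work-up
Reagents that add atoms: none
Why: Grignard reagent 3 adds once to the lactone carbonyl and forms the C9–C10 bond; the magnesium hemiketalate, stabilised by the gem-dimethyl group, does not collapse at low temperature, so a second addition is suppressed. Reaction type: Grignard mono-addition to a hindered lactone.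

**Step 2**
Reactants: 4 1-hydroxy-3,3,7-trimethyloct-7-en-4-one
Product: 5 1-(TBDPS-oxy)-3,3,7-trimethyloct-7-en-4-one
Conditions: TBDPSCl, imidazole, DMF, rt
Reagents that add atoms: tert-butyl(chloro)diphenylsilane, CC(C)(C)[Si](Cl)(c1ccccc1)c1ccccc1
Why: Silylation of the primary hydroxyl of the open form (the tertiary hemiketal hydroxyl does not react) drains the equilibrium and fixes C10 as a ketone. Reaction type: silyl ether formation.

**Step 3**
Reactants: 5 1-(TBDPS-oxy)-3,3,7-trimethyloct-7-en-4-one
Product: 6 (4S)-1-(TBDPS-oxy)-3,3,7-trimethyloct-7-en-4-ol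
Conditions: (R)-2-methyl-CBS-oxazaborolidine (0.2 equiv), catecholborane, toluene, −78 to −20 °C
Reagents that add atoms: none
Why: Corey–Bakshi–Shibata reduction: the ketone binds with the tertiary alkyl group (C11) as the large and the CH2 chain (C9) as the small substituent, so the (R)-catalyst should deliver hydride to give the (4S)-carbinol, which is C10 of the target. Catecholborane at low temperature leaves the 1,1-disubstituted alkene untouched.

**Step 4**
Reactants: 6 (4S)-1-(TBDPS-oxy)-3,3,7-trimethyloct-7-en-4-ol
Product: 7 [(2S,5S)-5-[4-(TBDPS-oxy)-2-methylbutan-2-yl]-2-methyloxolan-2-yl]methanol (Ox-CH2OH)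
Conditions: Co(modp)2 (0.1 equiv; modp = 1-morpholinocarbamoyl-4,4-dimethylpentane-1,3-dionate), tBuOOH (0.1 equiv), O2 (1 atm), iPrOH, 55 °C
Reagents that add atoms: dioxygen, O=O
Why: Cobalt-catalysed aerobic oxidative cyclisation of a pent-4-en-1-ol: the C10 oxygen adds to C7 in the 5-exo-trig mode and the C6 radical is oxygenated by O2 and reduced to CH2OH. The 2,5-trans preference inherent in this cyclisation places the new CH2OH (C6) trans to the C10 side chain, which sets C7 as S.

**Step 5**
Reactants: 7 Ox-CH2OH
Product: 8 (2S,5S)-5-[4-(TBDPS-oxy)-2-methylbutan-2-yl]-2-methyloxolane-2-carbaldehyde (Ox-CHO)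
Conditions: Dess–Martin periodinane, CH2Cl2, rt
Reagents that add atoms: none
Why: Dess–Martin oxidation of a neopentyl-type primary alcohol; the aldehyde has no α-hydrogen and cannot epimerise at C7.

**Step 6**
Reactants: 8 Ox-CHO
Product: 9 (2S,5S)-5-[4-(TBDPS-oxy)-2-methylbutan-2-yl]-2-ethynyl-2-methyloxolane (Ox-C≡CH)
Conditions: dimethyl (1-diazo-2-oxopropyl)phosphonate, K2CO3, MeOH, 0 °C to rt
Reagents that add atoms: dimethyl (1-diazo-2-oxopropyl)phosphonate, COP(=O)(OC)C(=[N+]=[N-])C(C)=O
Why: Ohira–Bestmann homologation: the diazomethylphosphonate anion released by methanolysis adds to the aldehyde, and loss of phosphate and N2 with 1,2-hydrogen shift gives the terminal alkyne. This adds C5 without touching C7.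

**Step 7**
Reactants: 10 prop-2-yn-1-ol
Product: 12 (2Z)-3-iodo-2-methylprop-2-en-1-ol, via 4-methyl-2,5-dihydro-1,2-oxamagnesole 11 (not isolated)
Conditions: MeMgBr (2.5 equiv), CuI (0.1 equiv), THF, −10 °C to rt; then I2, −78 to 0 °C
Reagents that add atoms: methylmagnesium bromide, C[Mg]Br; iodine, II
Why: Copper-catalysed carbomagnesiation of the propargylic alkoxide: methyl adds to the internal alkyne carbon and magnesium to the terminal one in an anti sense, held in the five-membered chelate 11. Iodinolysis with retention gives the Z-iodide (iodine cis to CH2OH), which fixes the C2=C3 geometry of ring A from the outset.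

**Step 8**
Reactants: 12 (2Z)-3-iodo-2-methylprop-2-en-1-ol
Product: 13 triethyl{[(2Z)-3-iodo-2-methylprop-2-en-1-yl]oxy}silane
Conditions: TESCl, imidazole, CH2Cl2, 0 °C
Reagents that add atoms: chlorotriethylsilane, CC[Si](Cl)(CC)CC
Why: Standard silylation; a primary TES ether is chosen because it can later be removed in the presence of a tertiary TES ether and a TBDPS ether.

**Step 9**
Reactants: 13 triethyl{[(2Z)-3-iodo-2-methylprop-2-en-1-yl]oxy}silane; 14 dimethyl oxalate
Product: 16 methyl (3Z)-4-methyl-2-oxo-5-(TES-oxy)pent-3-enoate, via [(1Z)-2-methyl-3-(triethylsilyloxy)prop-1-en-1-yl]lithium 15 (not isolated)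
Conditions: tBuLi (2 equiv), Et2O, −78 °C; cannulation into 14 (3 equiv), THF, −78 °C; AcOH quench at −78 °C
Reagents that add atoms: none
Why: Iodine–lithium exchange proceeds with retention of alkene geometry, and inverse addition to excess oxalate gives a tetrahedral adduct that is stable at −78 °C, so acylation stops after one addition and forms the C1–C2 bond. Reaction type: acylation of an alkenyllithium with a dialkyl oxalate.

**Step 10**
Reactants: 9 Ox-C≡CH; 16 methyl (3Z)-4-methyl-2-oxo-5-(TES-oxy)pent-3-enoate
Product: 17 methyl (2S,3Z)-2-hydroxy-4-methyl-2-[(Ox)ethynyl]-5-(TES-oxy)pent-3-enoate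
Conditions: Zn(OTf)2 (0.3 equiv), 2-(dimethylamino)-1-(4-nitrophenyl)-3-(tert-butyldimethylsilyloxy)propan-1-ol (0.33 equiv, antipode as in the remark), Et3N (0.5 equiv), toluene, 50 °C
Reagents that add atoms: none
Why: Zinc-mediated catalytic asymmetric alkynylation of an α-keto ester: the zinc acetylide formed in situ from 9 adds to the chelated keto ester inside the chiral amino alcohol complex, forming C1–C5 and setting C1 by catalyst control (Si-face delivery gives 2S). Conjugate addition is disfavoured because the enone β-carbon is fully substituted.

**Step 11**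
Reactants: 17 methyl (2S,3Z)-2-hydroxy-4-methyl-2-[(Ox)ethynyl]-5-(TES-oxy)pent-3-enoate
Product: 18 methyl (2S,3Z)-4-methyl-2-[(Ox)ethynyl]-2,5-bis(TES-oxy)pent-3-enoate
Conditions: TESOTf, 2,6-lutidine, CH2Cl2, −78 to 0 °C
Reagents that add atoms: triethylsilyl trifluoromethanesulfonate, CC[Si](CC)(CC)OS(=O)(=O)C(F)(F)F
Why: A silyl triflate with a hindered pyridine base silylates the tertiary propargylic alcohol. This blocks hemiacetal formation with the later Z-aldehyde and protects C1 through the organometallic steps.

**Step 12**
Reactants: 18 methyl (2S,3Z)-4-methyl-2-[(Ox)ethynyl]-2,5-bis(TES-oxy)pent-3-enoate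
Product: 19 methyl (2S,3Z)-5-hydroxy-4-methyl-2-[(Ox)ethynyl]-2-(TES-oxy)pent-3-enoate
Conditions: HF·pyridine, pyridine, THF, 0 °C, short contact
Reagents that add atoms: none
Why: Buffered fluoride cleaves the unhindered primary allylic TES ether much faster than the tertiary TES or the TBDPS ether. Low temperature and non-basic conditions are chosen so that the Z-allylic alcohol does not lactonise onto the C15 ester.

**Step 13**
Reactants: 19 methyl (2S,3Z)-5-hydroxy-4-methyl-2-[(Ox)ethynyl]-2-(TES-oxy)pent-3-enoate
Product: 20 methyl (2S,3Z)-4-methyl-5-oxo-2-[(Ox)ethynyl]-2-(TES-oxy)pent-3-enoate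
Conditions: MnO2 (excess), CH2Cl2, rt, dark
Reagents that add atoms: none
Why: MnO2 oxidises the allylic alcohol under neutral heterogeneous conditions, which should preserve the Z geometry of the α-methyl enal; 20 is used at once.

**Step 14**
Reactants: 20 methyl (2S,3Z)-4-methyl-5-oxo-2-[(Ox)ethynyl]-2-(TES-oxy)pent-3-enoate
Product: 21 methyl (1S,5Z)-3-methyl-5-[(Ox)methylidene]-1,4-bis(TES-oxy)cyclopent-2-ene-1-carboxylate (C4 epimer undefined)
Conditions: Ni(COD)2 (0.2 equiv), PBu3 (0.4 equiv), Et3SiH (5 equiv), THF, 0 °C to rt; 20 added slowly, final 0.02 M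
Reagents that add atoms: triethylsilane, CC[SiH](CC)CC
Why: Zerovalent nickel carrying PBu3 binds the C5≡C6 alkyne and the C4 aldehyde of 20 side by side and couples them oxidatively to an oxanickelacyclopentene in which C4–C5 is formed and nickel sits on C6, necessarily cis to C4. σ-Bond metathesis of the Ni–O bond with Et3SiH silylates the C4 oxygen and leaves an alkenylnickel hydride, whose reductive elimination puts hydrogen on C6 with retention and returns zerovalent nickel. The closest known reaction type is the nickel-catalysed reductive cyclisation of alkynals with trialkylsilanes to 2-alkylidenecycloalkanol silyl ethers; what has no direct counterpart is that the aldehyde is conjugated and the tether contains a Z-alkene. Ring A closes in the 5-exo-dig mode, because the three-atom C3=C2–C1 tether allows only the five-membered metallacycle. The new C4 centre is under weak substrate control by the C1 substituents and needs none, since C4 becomes a carbonyl carbon in step 18. The step needs 1,2- and not 1,4-reactivity of the enal, C4–C5 and not C4–C6 bonding, and syn addition: the first is secured because the enal β-carbon C2 is bonded to C1 and cannot reach either alkyne carbon in a ring of workable size, the second by the tether, and the third by the metallacycle, so that C7 ends trans to C4 and cis to C1, the 5E arrangement of 31 (descriptor 5Z in 21). The Z geometry of the enal and the quaternary C1 hold aldehyde and alkyne within bonding distance, and premixing nickel with the phosphine and adding 20 slowly into excess silane keeps free phosphine and idle enal low, so that the enal should cyclise before it can isomerise. The ester, the silyl ethers and the oxolane are inert to the catalyst.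

**Step 15**
Reactants: 21 methyl (1S,5Z)-3-methyl-5-[(Ox)methylidene]-1,4-bis(TES-oxy)cyclopent-2-ene-1-carboxylate
Product: 22 (1S,5Z)-3-methyl-5-[(Ox)methylidene]-1,4-bis(TES-oxy)cyclopent-2-ene-1-carbaldehyde
Conditions: iBu2AlH (1.5 equiv), CH2Cl2, −78 °C; aqueous Rochelle salt work-up
Reagents that add atoms: none
Why: DIBAL reduction of an α-silyloxy ester at −78 °C stops at the chelated aluminium hemiacetal, which releases the aldehyde on work-up; the quaternary C1 cannot epimerise.

**Step 16**
Reactants: 22 (1S,5Z)-3-methyl-5-[(Ox)methylidene]-1,4-bis(TES-oxy)cyclopent-2-ene-1-carbaldehyde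
Product: 23 1-[(1S,5Z)-3-methyl-5-[(Ox)methylidene]-1,4-bis(TES-oxy)cyclopent-2-en-1-yl]-2-methylprop-2-en-1-ol (C15 epimers)
Conditions: isopropenylmagnesium bromide, THF, −78 to −40 °C; quench cold
Reagents that add atoms: isopropenylmagnesium bromide, C=C(C)[Mg]Br
Why: Grignard addition to the aldehyde forms C14–C15; the C15 configuration is irrelevant because the carbinol is oxidised in step 18. Quenching cold prevents migration of the C1 silyl group to the new alkoxide.

**Step 17**
Reactants: 23 1-[(1S,5Z)-3-methyl-5-[(Ox)methylidene]-1,4-bis(TES-oxy)cyclopent-2-en-1-yl]-2-methylprop-2-en-1-ol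
Product: 24 (4S,5Z)-4-(1-hydroxy-2-methylprop-2-en-1-yl)-2-methyl-5-[(Ox)methylidene]-4-(TES-oxy)cyclopent-2-en-1-ol
Conditions: HF·pyridine, pyridine, THF, 0 °C
Reagents that add atoms: none
Why: Buffered HF·pyridine cleaves the secondary allylic TES ether at C4 faster than the tertiary TES ether at C1 and the TBDPS ether. Fluoride is used in place of protic acid because C4 is doubly allylic and would ionise.

**Step 18**
Reactants: 24 (4S,5Z)-4-(1-hydroxy-2-methylprop-2-en-1-yl)-2-methyl-5-[(Ox)methylidene]-4-(TES-oxy)cyclopent-2-en-1-ol
Product: 25 (4S,5E)-2-methyl-4-(2-methylprop-2-enoyl)-5-[(Ox)methylidene]-4-(TES-oxy)cyclopent-2-en-1-one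
Conditions: Dess–Martin periodinane (3 equiv), NaHCO3, CH2Cl2, 0 °C to rt
Reagents that add atoms: none
Why: Dess–Martin oxidation of both secondary allylic alcohols gives the C4 dienone and the C15 methacryloyl ketone in one operation. The exocyclic alkene is not touched (descriptor now 5E), and the product carries the 4-oxy-5-alkylidenecyclopent-2-enone motif found in stable natural cross-conjugated dienones.

**Step 19**
Reactants: 25 (4S,5E)-2-methyl-4-(2-methylprop-2-enoyl)-5-[(Ox)methylidene]-4-(TES-oxy)cyclopent-2-en-1-one
Product: 26 (4S,5E)-4-hydroxy-5-{[(2S,5S)-5-(4-hydroxy-2-methylbutan-2-yl)-2-methyloxolan-2-yl]methylidene}-2-methyl-4-(2-methylprop-2-enoyl)cyclopent-2-en-1-one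
Conditions: HF·pyridine (excess), THF, 0 °C to rt
Reagents that add atoms: none
Why: Excess HF·pyridine removes the tertiary TES ether and the primary TBDPS ether together; the acidic, non-nucleophilic medium is compatible with both enones.

**Step 20**
Reactants: 26 (4S,5E)-4-hydroxy-5-{[(2S,5S)-5-(4-hydroxy-2-methylbutan-2-yl)-2-methyloxolan-2-yl]methylidene}-2-methyl-4-(2-methylprop-2-enoyl)cyclopent-2-en-1-one
Product: 27 3-[(2S,5S)-5-{(E)-[(2S)-2-hydroxy-4-methyl-2-(2-methylprop-2-enoyl)-5-oxocyclopent-3-en-1-ylidene]methyl}-5-methyloxolan-2-yl]-3-methylbutanoic acid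
Conditions: TEMPO (0.2 equiv), PhI(OAc)2 (2.5 equiv), MeCN/aqueous pH 7 buffer, rt
Reagents that add atoms: water, O
Why: Oxoammonium-mediated oxidation takes the primary alcohol through the aldehyde hydrate to the acid; the tertiary alcohol and the enones are inert to it.

**Step 21**
Reactants: 27 3-[(2S,5S)-5-{(E)-[(2S)-2-hydroxy-4-methyl-2-(2-methylprop-2-enoyl)-5-oxocyclopent-3-en-1-ylidene]methyl}-5-methyloxolan-2-yl]-3-methylbutanoic acid
Product: 29 3-[(2S,5S)-5-{(E)-[(2S)-2-acetoxy-4-methyl-2-(2-methylprop-2-enoyl)-5-oxocyclopent-3-en-1-ylidene]methyl}-5-methyloxolan-2-yl]-3-methylbutanoic acid, via acetoxy mixed acetic anhydride 28 (not isolated)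
Conditions: Ac2O, DMAP, pyridine, rt; then H2O/THF
Reagents that add atoms: acetic anhydride, CC(=O)OC(C)=O; water, O
Why: DMAP-catalysed acetylation of the tertiary α-ketol; the carboxyl group is converted in passing into the mixed anhydride 28, which water hydrolyses back to the acid. Installing the acetate here means that no base treatment follows once C14 is set.

**Step 22**
Reactants: 29 3-[(2S,5S)-5-{(E)-[(2S)-2-acetoxy-4-methyl-2-(2-methylprop-2-enoyl)-5-oxocyclopent-3-en-1-ylidene]methyl}-5-methyloxolan-2-yl]-3-methylbutanoic acid
Product: 30 1,3-dioxoisoindolin-2-yl ester of 29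
Conditions: N-hydroxyphthalimide, N,N'-diisopropylcarbodiimide, CH2Cl2, 0 °C to rt
Reagents that add atoms: N-hydroxyphthalimide, O=C1c2ccccc2C(=O)N1O
Why: Carbodiimide coupling gives the redox-active ester; no nucleophilic catalyst is added, so that the N-oxide anion does not add to the methacryloyl group.

**Step 23**
Reactants: 30 1,3-dioxoisoindolin-2-yl ester of 29
Product: 31 target, (1S,5E,7S,10S,14R)-1-acetoxy-4,15-dioxo tricycle in the numbering of the first section
Conditions: Ru(bpy)3(PF6)2 (0.02 equiv), Hantzsch ester (1.5 equiv), CH2Cl2, 0.002 M, blue LEDs, rt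
Reagents that add atoms: none
Why: Decarboxylative Giese macrocyclisation: single-electron reduction of the N-acyloxyphthalimide by the photoreduced ruthenium complex releases CO2 and the primary C12 radical, which adds to the terminal C13 methylene of the methacryloyl ketone (12-endo-trig, ring C) at high dilution, and the α-keto C14 radical then takes a hydrogen atom from the Hantzsch ester. C14 is set by substrate control in this hydrogen transfer (delivery from the open outer face of the macrocycle; the required outcome is 14R), which is the least secure stereochemical element of the route. Visible light and a sensitiser of low triplet energy are chosen so that the dienone geometry is not disturbed.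

## Compound list

1 | 3,3-dimethyloxolan-2-one | CC1(C)CCOC1=O | starting material
2 | 4-bromo-2-methylbut-1-ene | C=C(C)CCBr | starting material
3 | (3-methylbut-3-en-1-yl)magnesium bromide | C=C(C)CC[Mg]Br | intermediate (not isolated)
4 | 1-hydroxy-3,3,7-trimethyloct-7-en-4-one (with its cyclic hemiketal) | C=C(C)CCC(=O)C(C)(C)CCO | intermediate
5 | 1-(TBDPS-oxy)-3,3,7-trimethyloct-7-en-4-one | C=C(C)CCC(=O)C(C)(C)CCO[Si](c1ccccc1)(c1ccccc1)C(C)(C)C | intermediate
6 | (4S)-1-(TBDPS-oxy)-3,3,7-trimethyloct-7-en-4-ol | C=C(C)CC[C@H](O)C(C)(C)CCO[Si](c1ccccc1)(c1ccccc1)C(C)(C)C | intermediate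
7 | [(2S,5S)-5-[4-(TBDPS-oxy)-2-methylbutan-2-yl]-2-methyloxolan-2-yl]methanol | OC[C@]1(C)CC[C@H](O1)C(C)(C)CCO[Si](c1ccccc1)(c1ccccc1)C(C)(C)C | intermediate
8 | (2S,5S)-5-[4-(TBDPS-oxy)-2-methylbutan-2-yl]-2-methyloxolane-2-carbaldehyde | O=C[C@]1(C)CC[C@H](O1)C(C)(C)CCO[Si](c1ccccc1)(c1ccccc1)C(C)(C)C | intermediate
9 | (2S,5S)-5-[4-(TBDPS-oxy)-2-methylbutan-2-yl]-2-ethynyl-2-methyloxolane | C#C[C@]1(C)CC[C@H](O1)C(C)(C)CCO[Si](c1ccccc1)(c1ccccc1)C(C)(C)C | intermediate
10 | prop-2-yn-1-ol | C#CCO | starting material
11 | 4-methyl-2,5-dihydro-1,2-oxamagnesole | CC1=C[Mg]OC1 | intermediate (not isolated)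
12 | (2Z)-3-iodo-2-methylprop-2-en-1-ol | I/C=C(/C)CO | intermediate
13 | triethyl{[(2Z)-3-iodo-2-methylprop-2-en-1-yl]oxy}silane | I/C=C(/C)CO[Si](CC)(CC)CC | intermediate
14 | dimethyl oxalate | COC(=O)C(=O)OC | starting material
15 | [(1Z)-2-methyl-3-(triethylsilyloxy)prop-1-en-1-yl]lithium | [Li]/C=C(/C)CO[Si](CC)(CC)CC | intermediate (not isolated)
16 | methyl (3Z)-4-methyl-2-oxo-5-(TES-oxy)pent-3-enoate | COC(=O)C(=O)/C=C(/C)CO[Si](CC)(CC)CC | intermediate
17 | methyl (2S,3Z)-2-hydroxy-4-methyl-2-[(Ox)ethynyl]-5-(TES-oxy)pent-3-enoate | COC(=O)[C@@](O)(C#C[C@]1(C)CC[C@H](O1)C(C)(C)CCO[Si](c1ccccc1)(c1ccccc1)C(C)(C)C)/C=C(/C)CO[Si](CC)(CC)CC | intermediate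
18 | methyl (2S,3Z)-4-methyl-2-[(Ox)ethynyl]-2,5-bis(TES-oxy)pent-3-enoate | COC(=O)[C@@](O[Si](CC)(CC)CC)(C#C[C@]1(C)CC[C@H](O1)C(C)(C)CCO[Si](c1ccccc1)(c1ccccc1)C(C)(C)C)/C=C(/C)CO[Si](CC)(CC)CC | intermediate
19 | methyl (2S,3Z)-5-hydroxy-4-methyl-2-[(Ox)ethynyl]-2-(TES-oxy)pent-3-enoate | COC(=O)[C@@](O[Si](CC)(CC)CC)(C#C[C@]1(C)CC[C@H](O1)C(C)(C)CCO[Si](c1ccccc1)(c1ccccc1)C(C)(C)C)/C=C(/C)CO | intermediate
20 | methyl (2S,3Z)-4-methyl-5-oxo-2-[(Ox)ethynyl]-2-(TES-oxy)pent-3-enoate (key-step precursor) | COC(=O)[C@@](O[Si](CC)(CC)CC)(C#C[C@]1(C)CC[C@H](O1)C(C)(C)CCO[Si](c1ccccc1)(c1ccccc1)C(C)(C)C)/C=C(/C)C=O | intermediate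
21 | methyl (1S,5Z)-3-methyl-5-[(Ox)methylidene]-1,4-bis(TES-oxy)cyclopent-2-ene-1-carboxylate (key-step product; C4 drawn as one epimer) | COC(=O)[C@]1(O[Si](CC)(CC)CC)C=C(C)[C@H](O[Si](CC)(CC)CC)/C1=C/[C@]1(C)CC[C@H](O1)C(C)(C)CCO[Si](c1ccccc1)(c1ccccc1)C(C)(C)C | intermediate
22 | (1S,5Z)-3-methyl-5-[(Ox)methylidene]-1,4-bis(TES-oxy)cyclopent-2-ene-1-carbaldehyde | O=C[C@]1(O[Si](CC)(CC)CC)C=C(C)[C@H](O[Si](CC)(CC)CC)/C1=C/[C@]1(C)CC[C@H](O1)C(C)(C)CCO[Si](c1ccccc1)(c1ccccc1)C(C)(C)C | intermediate
23 | 1-[(1S,5Z)-3-methyl-5-[(Ox)methylidene]-1,4-bis(TES-oxy)cyclopent-2-en-1-yl]-2-methylprop-2-en-1-ol (C15 undefined) | C=C(C)C(O)[C@]1(O[Si](CC)(CC)CC)C=C(C)[C@H](O[Si](CC)(CC)CC)/C1=C/[C@]1(C)CC[C@H](O1)C(C)(C)CCO[Si](c1ccccc1)(c1ccccc1)C(C)(C)C | intermediate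
24 | (4S,5Z)-4-(1-hydroxy-2-methylprop-2-en-1-yl)-2-methyl-5-[(Ox)methylidene]-4-(TES-oxy)cyclopent-2-en-1-ol | C=C(C)C(O)[C@]1(O[Si](CC)(CC)CC)C=C(C)[C@H](O)/C1=C/[C@]1(C)CC[C@H](O1)C(C)(C)CCO[Si](c1ccccc1)(c1ccccc1)C(C)(C)C | intermediate
25 | (4S,5E)-2-methyl-4-(2-methylprop-2-enoyl)-5-[(Ox)methylidene]-4-(TES-oxy)cyclopent-2-en-1-one | C=C(C)C(=O)[C@]1(O[Si](CC)(CC)CC)C=C(C)C(=O)/C1=C/[C@]1(C)CC[C@H](O1)C(C)(C)CCO[Si](c1ccccc1)(c1ccccc1)C(C)(C)C | intermediate
26 | (4S,5E)-4-hydroxy-5-{[(2S,5S)-5-(4-hydroxy-2-methylbutan-2-yl)-2-methyloxolan-2-yl]methylidene}-2-methyl-4-(2-methylprop-2-enoyl)cyclopent-2-en-1-one | C=C(C)C(=O)[C@]1(O)C=C(C)C(=O)/C1=C/[C@]1(C)CC[C@H](O1)C(C)(C)CCO | intermediate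
27 | 3-[(2S,5S)-5-{(E)-[(2S)-2-hydroxy-4-methyl-2-(2-methylprop-2-enoyl)-5-oxocyclopent-3-en-1-ylidene]methyl}-5-methyloxolan-2-yl]-3-methylbutanoic acid | C=C(C)C(=O)[C@]1(O)C=C(C)C(=O)/C1=C/[C@]1(C)CC[C@H](O1)C(C)(C)CC(=O)O | intermediate
28 | mixed acetic anhydride of 29 | C=C(C)C(=O)[C@]1(OC(C)=O)C=C(C)C(=O)/C1=C/[C@]1(C)CC[C@H](O1)C(C)(C)CC(=O)OC(C)=O | intermediate (not isolated)
29 | 3-[(2S,5S)-5-{(E)-[(2S)-2-acetoxy-4-methyl-2-(2-methylprop-2-enoyl)-5-oxocyclopent-3-en-1-ylidene]methyl}-5-methyloxolan-2-yl]-3-methylbutanoic acid | C=C(C)C(=O)[C@]1(OC(C)=O)C=C(C)C(=O)/C1=C/[C@]1(C)CC[C@H](O1)C(C)(C)CC(=O)O | intermediate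
30 | 1,3-dioxoisoindolin-2-yl ester of 29 | C=C(C)C(=O)[C@]1(OC(C)=O)C=C(C)C(=O)/C1=C/[C@]1(C)CC[C@H](O1)C(C)(C)CC(=O)ON1C(=O)c2ccccc2C1=O | intermediate
31 | target, (1S,5E,7S,10S,14R) | CC(=O)O[C@@]12C=C(C)C(=O)/C1=C/[C@]1(C)CC[C@H](O1)C(C)(C)CC[C@@H](C)C2=O | target

## Step count and least certain steps

Total step count: 23. Longest linear sequence: 20 steps (steps 1–6 and 10–23); the keto ester branch (steps 7–9) has 3 steps.

**Step 14 (key step).**
- What may go wrong: the enal may isomerise from Z to E by phosphine addition–elimination before it cyclises, or its C=C or C=O bond may be hydrosilylated, because the alkyne lies between two fully substituted carbons and engages slowly. An E-enal cannot reach C5. A carbene ligand such as IMes or the bulkier PCy3 would be tried first as a change of conditions.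
- Fallback, from 20 back to 21: hydrogen-mediated reductive cyclisation with a cationic rhodium catalyst (Rh(COD)2OTf, a chelating biaryl bisphosphine, H2 at 1 atm, 1,2-dichloroethane). This uses no silane and no free monophosphine, and forms the same C4–C5 bond by syn addition through an oxarhodacycle that is opened by hydrogen. It should give the free C4 carbinol, methyl (1S,5Z)-4-hydroxy-3-methyl-5-[(Ox)methylidene]-1-(TES-oxy)cyclopent-2-ene-1-carboxylate F1, which is silylated with TESCl and imidazole to rejoin the route at 21.

**Step 23.**
- What may go wrong: poor facial selectivity in the hydrogen transfer to the macrocyclic C14 radical, since only the ring conformation controls it. Premature reduction of the C12 radical before ring closure is the second risk. Addition to C6 of the dienone is not expected, because C6 and C11 are trans on ring B.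
- Fallback, from 30 back to 31: the ring closure is run without regard to the C14 outcome, and the C14 epimer of the target F2, formed beside 31, is equilibrated through its C15 enol(ate) with a catalytic amidine base (DBU, toluene, rt). C14–H is the only enolisable position next to C15, so stereocontrol changes from kinetic to thermodynamic. This rests on the expectation that the configuration found in the natural product is the more stable one in the ring.

**Step 10.**
- What may go wrong: insufficient facial discrimination at the C1 ketone with so large an alkyne, or Z-to-E isomerisation of the keto ester under Lewis acid and amine at 50 °C.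
- Fallback, from 9 and 16 back to 17: 9 is deprotonated (LiN(SiMe3)2, THF, −78 °C) to the lithium acetylide of 9 F3, which adds to 16 at −78 °C without facial control. Because 9 is a single enantiomer, 17 and its C1 epimer, methyl (2R,3Z)-2-hydroxy-4-methyl-2-[(Ox)ethynyl]-5-(TES-oxy)pent-3-enoate F4, are diastereomers and are separated by chromatography. Catalyst control is traded for separation at the cost of half the material.

**Step 12.**
- What may go wrong: lactonisation of the freed Z-allylic alcohol onto the C15 ester (a six-membered ring, favoured by the Z-alkene and the quaternary C1), or partial loss of the C1 silyl group.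
- Fallback, from 18 directly to 20: Swern oxidation of the bis-silyl ether ((COCl)2, DMSO, CH2Cl2, −78 to −30 °C; then Et3N). This cleaves and oxidises a primary TES ether in one operation while tertiary TES and TBDPS ethers remain, so no free alcohol is ever present. The fallback creates no new compound (F0) and replaces steps 12 and 13.

**Step 1.**
- What may go wrong: a second addition of 3 after ring opening of the hemiketalate.
- Fallback, from 1 back to 5: 1 is opened with MeNH(OMe)·HCl and Me2AlCl to 4-hydroxy-N-methoxy-N,2,2-trimethylbutanamide F5, which is silylated at once (TBDPSCl, imidazole) to 4-(TBDPS-oxy)-N-methoxy-N,2,2-trimethylbutanamide F6. Grignard reagent 3 then adds once to the N-methoxy-N-methylamide, by way of its stable chelate, to give 5.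

## Further compounds

F1 | step 14 | methyl (1S,5Z)-4-hydroxy-3-methyl-5-[(Ox)methylidene]-1-(TES-oxy)cyclopent-2-ene-1-carboxylate (C4 drawn as one epimer) | COC(=O)[C@]1(O[Si](CC)(CC)CC)C=C(C)[C@H](O)/C1=C/[C@]1(C)CC[C@H](O1)C(C)(C)CCO[Si](c1ccccc1)(c1ccccc1)C(C)(C)C
F2 | step 23 | C14 epimer of 31, (1S,5E,7S,10S,14S) | CC(=O)O[C@@]12C=C(C)C(=O)/C1=C/[C@]1(C)CC[C@H](O1)C(C)(C)CC[C@H](C)C2=O
F3 | step 10 | lithium acetylide of 9 | [Li]C#C[C@]1(C)CC[C@H](O1)C(C)(C)CCO[Si](c1ccccc1)(c1ccccc1)C(C)(C)C
F4 | step 10 | methyl (2R,3Z)-2-hydroxy-4-methyl-2-[(Ox)ethynyl]-5-(TES-oxy)pent-3-enoate | COC(=O)[C@](O)(C#C[C@]1(C)CC[C@H](O1)C(C)(C)CCO[Si](c1ccccc1)(c1ccccc1)C(C)(C)C)/C=C(/C)CO[Si](CC)(CC)CC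
F0 | step 12 | none | none
F5 | step 1 | 4-hydroxy-N-methoxy-N,2,2-trimethylbutanamide | CON(C)C(=O)C(C)(C)CCO
F6 | step 1 | 4-(TBDPS-oxy)-N-methoxy-N,2,2-trimethylbutanamide | CON(C)C(=O)C(C)(C)CCO[Si](c1ccccc1)(c1ccccc1)C(C)(C)C
A1 | alternative 1 | macrocyclic C15 allylic alcohol with C14 methylene and C1 TES ether (C15 drawn as one epimer) | CC[Si](CC)(CC)O[C@@]12C=C(C)C(=O)/C1=C/[C@]1(C)CC[C@H](O1)C(C)(C)CCC(=C)[C@H]2O
A2 | alternative 1 | seco C15 aldehyde with C14 alkenyl iodide and C1 TES ether | O=C[C@]1(O[Si](CC)(CC)CC)C=C(C)C(=O)/C1=C/[C@]1(C)CC[C@H](O1)C(C)(C)CCC(I)=C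
A3 | alternative 2 | 2,5-trans 5-methyl-2-(2-methylbut-3-en-2-yl)-5-(TBDPS-oxymethyl)oxolan-3-one | CC(C)(C)[Si](c1ccccc1)(c1ccccc1)OC[C@]1(C)CC(=O)[C@H](O1)C(C)(C)C=C
A4 | alternative 2 | 1-diazo-4-methyl-4-(3-methylbut-2-en-1-yloxy)-5-(TBDPS-oxy)pentan-2-one | CC(C)(C)[Si](c1ccccc1)(c1ccccc1)OC[C@@](C)(OCC=C(C)C)CC(=O)C=[N+]=[N-]
A5 | alternative 3 | [(2S,5S)-5-[4-(TBDPS-oxy)-2-methylbutan-2-yl]-2-methyloxolan-2-yl]methanol (same as 7) | OC[C@]1(C)CC[C@H](O1)C(C)(C)CCO[Si](c1ccccc1)(c1ccccc1)C(C)(C)C
A6 | alternative 3 | (4S)-1-(TBDPS-oxy)-3,3,7-trimethyloct-7-en-4-ol (same as 6) | C=C(C)CC[C@H](O)C(C)(C)CCO[Si](c1ccccc1)(c1ccccc1)C(C)(C)C
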